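**Retrosynthetic overview**
1. End game, no ring formation: C3 aroylation, C1 bridgehead prenylation and O-deprotection of a bicyclo[3.3.1]non-3-ene-2,9-dione; the C2 carbonyl comes from allylic oxidation of an enol ether.
2. Key disconnection C1–C8 (ring B, the only ring-forming step, formed last): a tertiary fluoride is ionised and closes onto one of two diastereotopic enol ethers of a 6,6-dialkyl-1,5-dimethoxycyclohexa-1,4-diene; the C7 centre alone sets C1 and C5.
3. Ring A is the pre-existing six-membered ring of 1,3-dimethoxybenzene (Birch reduction), C-alkylated twice at the carbon between the methoxy groups (chiral side chain, then geranyl bromide).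
4. Side chain: Evans deconjugative prenylation of a senecioyl imide gives (S)-lavandulol, then chemoselective Markovnikov hydrofluorination.
5. This replaces the usual malonyl or Dieckmann annulation onto a chiral cyclohexanone and the biomimetic dearomative annulation of an acylphloroglucinol.

Assumption: the SMILES is read as the (1S,5S,7R) enantiomer with the C7 prenyl group exo (cis to both bridgehead side chains), the drawn 4-hydroxy-2-one enol being one tautomer of the β-triketone; core numbering C1 (prenyl bridgehead), C2, C3 (aroyl), C4, C5 (geranyl bridgehead), C6 (CH2), C7 (CH-prenyl), C8 (CMe2), C9 (bridging C=O); prenyl = 3-methylbut-2-en-1-yl, geranyl = (2E)-3,7-dimethylocta-2,6-dien-1-yl.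

**Route**

Step 1
Reactants: 1 (S)-4-benzyl-1,3-oxazolidin-2-one; 2 3-methylbut-2-enoyl chloride
Product: 4 (S)-4-benzyl-3-(3-methylbut-2-enoyl)-1,3-oxazolidin-2-one, via N-lithio oxazolidinone 3 (not isolated)
Conditions: n-BuLi, THF, −78 °C; then 2, −78 → 0 °C
Reagents that add atoms: none
Why: N-acylation of the lithiated Evans auxiliary by an acid chloride (imide formation); no stereocentre is formed.

Step 2
Reactants: 4 (S)-4-benzyl-3-(3-methylbut-2-enoyl)-1,3-oxazolidin-2-one; 5 1-bromo-3-methylbut-2-ene (prenyl bromide)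
Product: 7 (S)-4-benzyl-3-[(2S)-5-methyl-2-(prop-1-en-2-yl)hex-4-enoyl]-1,3-oxazolidin-2-one, via sodium dienolate 6 (not isolated)
Conditions: NaN(SiMe3)2, THF, −78 °C; then 5, −78 → −40 °C
Reagents that add atoms: none
Why: Evans asymmetric alkylation in its deconjugative form, in which γ-deprotonation gives the chelated (Z)-dienolate that is prenylated at the α-carbon on the face opposite the benzyl group, setting the (S) centre that becomes C7 and leaving the isopropenyl group.

Step 3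
Reactants: 7 (S)-4-benzyl-3-[(2S)-5-methyl-2-(prop-1-en-2-yl)hex-4-enoyl]-1,3-oxazolidin-2-one
Product: 8 (2S)-5-methyl-2-(prop-1-en-2-yl)hex-4-en-1-ol ((S)-lavandulol)
Conditions: LiBH4, H2O (1 equiv), Et2O, 0 °C
Reagents that add atoms: none
Why: Reductive cleavage of the N-acyl oxazolidinone by borohydride gives the primary alcohol without epimerising the non-conjugated α-centre and returns the auxiliary.

Step 4
Reactants: 8 (2S)-5-methyl-2-(prop-1-en-2-yl)hex-4-en-1-ol
Product: 9 (2R)-2-(2-fluoropropan-2-yl)-5-methylhex-4-en-1-ol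
Conditions: [N,N′-bis(3,5-di-tert-butylsalicylidene)-1,2-cyclohexanediaminato]cobalt (C36H52CoN2O2, divalent cobalt, 5 mol %), N-fluoro-2,4,6-trimethylpyridinium tetrafluoroborate, (HMe2Si)2O, PhCF3, 0 °C
Reagents that add atoms: N-fluoro-2,4,6-trimethylpyridinium tetrafluoroborate, Cc1cc(C)[n+](F)c(C)c1.F[B-](F)(F)F
Why: Cobalt-hydride hydrogen-atom-transfer (Mukaiyama-type) Markovnikov hydrofluorination, in which the bulky Co–H engages the unhindered 1,1-disubstituted alkene far faster than the trisubstituted prenyl alkene; the stereocentre is untouched (the descriptor becomes R only through CIP priority).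

Step 5
Reactants: 10 1,3-dimethoxybenzene
Product: 11 1,5-dimethoxycyclohexa-1,4-diene
Conditions: Li, NH3 (l), t-BuOH, THF, −78 °C; then NH4Cl
Reagents that add atoms: none
Why: Birch reduction of resorcinol dimethyl ether gives the 2,5-dihydro product with both methoxy groups on sp2 carbons.

Step 6
Reactants: 11 1,5-dimethoxycyclohexa-1,4-diene; 9 (2R)-2-(2-fluoropropan-2-yl)-5-methylhex-4-en-1-ol
Product: 14 6-[(2R)-2-(2-fluoropropan-2-yl)-5-methylhex-4-en-1-yl]-1,5-dimethoxycyclohexa-1,4-diene, via triflate 12 (not isolated), via lithiated diene 13 (not isolated)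
Conditions: 9, Tf2O, 2,6-lutidine, CH2Cl2, −78 °C (crude 12); separately 11 (1.3 equiv), t-BuLi (1.2 equiv), THF, −78 °C; combine, −78 → −40 °C
Reagents that add atoms: none
Why: The ring CH2 between the two methoxy-bearing carbons is deprotonated (methoxy-chelated pentadienyl anion) and alkylated at its central carbon in an SN2 reaction, the triflate being chosen because the β-branched primary centre is slow as a halide; the side-chain stereocentre is not involved.

Step 7
Reactants: 14 6-[(2R)-2-(2-fluoropropan-2-yl)-5-methylhex-4-en-1-yl]-1,5-dimethoxycyclohexa-1,4-diene; 15 (2E)-1-bromo-3,7-dimethylocta-2,6-diene (geranyl bromide)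
Product: 17 6-geranyl-6-[(2R)-2-(2-fluoropropan-2-yl)-5-methylhex-4-en-1-yl]-1,5-dimethoxycyclohexa-1,4-diene, via tertiary dienyllithium 16 (not isolated)
Conditions: t-BuLi, THF, −78 °C; then 15, −78 → −40 °C
Reagents that add atoms: none
Why: A second deprotonation at the same doubly allylic carbon and SN2 alkylation at the primary carbon of the allylic bromide creates the quaternary carbon (future C5) with the E-alkene retained; the ring stays symmetrically substituted, so no new stereocentre arises.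

Step 8
Reactants: 17 6-geranyl-6-[(2R)-2-(2-fluoropropan-2-yl)-5-methylhex-4-en-1-yl]-1,5-dimethoxycyclohexa-1,4-diene
Product: 19 (1S,5S,7R)-5-geranyl-4-methoxy-8,8-dimethyl-7-prenylbicyclo[3.3.1]non-3-en-9-one, via oxocarbenium tetrafluoroborate 18 (not isolated)
Conditions: BF3·OEt2 (1.2 equiv), 2,6-di-tert-butyl-4-methylpyridine, CH2Cl2 (0.01 M), −78 → −40 °C; then aq. NaHCO3
Reagents that add atoms: water, O
Why: Proposed new method: BF3 abstracts fluoride from the tertiary C–F bond (proton-free ionisation, so neither the enol ethers nor the prenyl and geranyl alkenes are protonated) and the tertiary cation is captured by one of the two diastereotopic enol-ether β-carbons through a chair transition state of ring B with the C7 prenyl group equatorial, so the single (R) centre fixes both bridgeheads (1S,5S) and its own exo orientation, the bridged oxocarbenium ion (no Bredt-allowed proton loss) being hydrolysed to the C9 ketone on quench; the closest known reaction types are the Reetz α-tert-alkylation of enol ethers with tertiary halides under Lewis acids and the Lewis-acid epoxide-opening enol-ether cyclisations used to make bicyclo[3.3.1]nonane cores.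

Step 9
Reactants: 19 (1S,5S,7R)-5-geranyl-4-methoxy-8,8-dimethyl-7-prenylbicyclo[3.3.1]non-3-en-9-one
Product: 20 (1R,5S,7R)-5-geranyl-4-methoxy-8,8-dimethyl-7-prenylbicyclo[3.3.1]non-3-ene-2,9-dione
Conditions: t-BuOOH, PhI(OAc)2, K2CO3, EtOAc, −20 °C
Reagents that add atoms: tert-butyl hydroperoxide, CC(C)(C)OO
Why: Radical allylic C–H oxidation (tert-butylperoxyl radicals from hypervalent iodine and t-BuOOH) at C2, the only CH2 allylic to the electron-rich enol ether and therefore more activated than the allylic positions of the isolated trisubstituted alkenes, delivering the vinylogous ester (the C1 descriptor changes by CIP priority only).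

Step 10
Reactants: 21 3,4-dihydroxybenzoic acid
Product: 22 tert-butyldimethylsilyl 3,4-bis(tert-butyldimethylsilyloxy)benzoate
Conditions: TBSCl (3.5 equiv), imidazole, DMF, rt
Reagents that add atoms: tert-butyldimethylsilyl chloride, CC(C)(C)[Si](C)(C)Cl
Why: Exhaustive silylation of both phenols and the carboxylic acid (silyl ether and silyl ester formation).

Step 11
Reactants: 22 tert-butyldimethylsilyl 3,4-bis(tert-butyldimethylsilyloxy)benzoate
Product: 23 3,4-bis(tert-butyldimethylsilyloxy)benzoyl chloride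
Conditions: (COCl)2, DMF (cat.), CH2Cl2, 0 °C → rt
Reagents that add atoms: oxalyl chloride, ClC(=O)C(Cl)=O
Why: Direct silyl ester to acid chloride conversion with the Vilsmeier reagent under neutral conditions, which leaves the aryl silyl ethers intact.

Step 12
Reactants: 20 (1R,5S,7R)-5-geranyl-4-methoxy-8,8-dimethyl-7-prenylbicyclo[3.3.1]non-3-ene-2,9-dione; 23 3,4-bis(tert-butyldimethylsilyloxy)benzoyl chloride
Product: 25 (1S,5S,7R)-3-[3,4-bis(tert-butyldimethylsilyloxy)benzoyl]-5-geranyl-4-methoxy-8,8-dimethyl-7-prenylbicyclo[3.3.1]non-3-ene-2,9-dione, via C3 vinyllithium 24 (not isolated)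
Conditions: lithium 2,2,6,6-tetramethylpiperidide (LiTMP, 1.1 equiv), THF, −78 °C; then 23, −78 °C
Reagents that add atoms: none
Why: Directed vinylic lithiation at C3 between the carbonyl and the methoxy group (the C1 bridgehead proton is shielded by the adjacent gem-dimethyl group) followed by C-acylation with the acid chloride.

Step 13
Reactants: 25 (1S,5S,7R)-3-[3,4-bis(tert-butyldimethylsilyloxy)benzoyl]-5-geranyl-4-methoxy-8,8-dimethyl-7-prenylbicyclo[3.3.1]non-3-ene-2,9-dione; 5 1-bromo-3-methylbut-2-ene (prenyl bromide)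
Product: 27 (1S,5S,7R)-3-[3,4-bis(tert-butyldimethylsilyloxy)benzoyl]-5-geranyl-4-methoxy-8,8-dimethyl-1,7-diprenylbicyclo[3.3.1]non-3-ene-2,9-dione, via bridgehead C1 lithio species 26 (not isolated)
Conditions: lithium 2,2,6,6-tetramethylpiperidide (LiTMP, 1.5 equiv), THF, −78 °C; then 5, DMPU, −78 → −30 °C
Reagents that add atoms: none
Why: With C3 blocked the only acidic proton is the bridgehead C1–H flanked by the C2 and C9 carbonyls, and bridgehead lithiation followed by SN2 alkylation with the allylic bromide occurs with retention because the bicyclic frame fixes the configuration.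

Step 14
Reactants: 27 (1S,5S,7R)-3-[3,4-bis(tert-butyldimethylsilyloxy)benzoyl]-5-geranyl-4-methoxy-8,8-dimethyl-1,7-diprenylbicyclo[3.3.1]non-3-ene-2,9-dione
Product: 28 (1S,5S,7R)-3-(3,4-dihydroxybenzoyl)-5-geranyl-4-hydroxy-8,8-dimethyl-1,7-diprenylbicyclo[3.3.1]non-3-ene-2,9-dione (CNP0160101.3)
Conditions: LiOH, dioxane–H2O (degassed), 90 °C; then 1 M HCl to pH 3, 0 °C
Reagents that add atoms: lithium hydroxide, [Li+].[OH-]
Why: Hydroxide cleaves the vinylogous methyl ester by addition–elimination at C4 and the two phenolic silyl ethers by attack at silicon, the β-triketone being protected from retro-Claisen cleavage as its delocalised anion; no stereocentre is touched.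

**Compound list**
1 | (S)-4-benzyl-1,3-oxazolidin-2-one | O=C1N[C@@H](Cc2ccccc2)CO1 | starting material
2 | 3-methylbut-2-enoyl chloride | CC(C)=CC(Cl)=O | starting material
3 | lithium (S)-4-benzyl-2-oxo-1,3-oxazolidin-3-ide | [Li+].O=C1[N-][C@@H](Cc2ccccc2)CO1 | intermediate
4 | (S)-4-benzyl-3-(3-methylbut-2-enoyl)-1,3-oxazolidin-2-one | CC(C)=CC(=O)N1[C@@H](Cc2ccccc2)COC1=O | intermediate
5 | 1-bromo-3-methylbut-2-ene (prenyl bromide) | CC(C)=CCBr | starting material
6 | sodium (1Z)-1-[(4S)-4-benzyl-2-oxo-1,3-oxazolidin-3-yl]-3-methylbuta-1,3-dien-1-olate | [Na+].[O-]/C(=C\C(C)=C)N1[C@@H](Cc2ccccc2)COC1=O | intermediate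
7 | (S)-4-benzyl-3-[(2S)-5-methyl-2-(prop-1-en-2-yl)hex-4-enoyl]-1,3-oxazolidin-2-one | O=C(N1[C@@H](Cc2ccccc2)COC1=O)[C@@H](CC=C(C)C)C(C)=C | intermediate
8 | (2S)-5-methyl-2-(prop-1-en-2-yl)hex-4-en-1-ol ((S)-lavandulol) | OC[C@@H](CC=C(C)C)C(C)=C | intermediate
9 | (2R)-2-(2-fluoropropan-2-yl)-5-methylhex-4-en-1-ol | OC[C@@H](CC=C(C)C)C(C)(C)F | intermediate
10 | 1,3-dimethoxybenzene | COc1cccc(OC)c1 | starting material
11 | 1,5-dimethoxycyclohexa-1,4-diene | COC1=CCC=C(OC)C1 | intermediate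
12 | (2R)-2-(2-fluoropropan-2-yl)-5-methylhex-4-en-1-yl trifluoromethanesulfonate | FC(F)(F)S(=O)(=O)OC[C@@H](CC=C(C)C)C(C)(C)F | intermediate
13 | (2,6-dimethoxycyclohexa-2,5-dien-1-yl)lithium | [Li]C1C(OC)=CCC=C1OC | intermediate
14 | 6-[(2R)-2-(2-fluoropropan-2-yl)-5-methylhex-4-en-1-yl]-1,5-dimethoxycyclohexa-1,4-diene | COC1=CCC=C(OC)C1C[C@@H](CC=C(C)C)C(C)(C)F | intermediate
15 | (2E)-1-bromo-3,7-dimethylocta-2,6-diene (geranyl bromide) | CC(C)=CCC/C(C)=C/CBr | starting material
16 | {1-[(2R)-2-(2-fluoropropan-2-yl)-5-methylhex-4-en-1-yl]-2,6-dimethoxycyclohexa-2,5-dien-1-yl}lithium | [Li]C1(C[C@@H](CC=C(C)C)C(C)(C)F)C(OC)=CCC=C1OC | intermediate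
17 | 6-[(2E)-3,7-dimethylocta-2,6-dien-1-yl]-6-[(2R)-2-(2-fluoropropan-2-yl)-5-methylhex-4-en-1-yl]-1,5-dimethoxycyclohexa-1,4-diene | CC(C)=CCC/C(C)=C/CC1(C[C@@H](CC=C(C)C)C(C)(C)F)C(OC)=CCC=C1OC | intermediate
18 | C9 O-methyl oxocarbenium tetrafluoroborate of 19 (bridged cation formed on ring closure) | CC(C)=CCC/C(C)=C/C[C@]12C[C@@H](CC=C(C)C)C(C)(C)[C@H](CC=C1OC)C2=[O+]C.F[B-](F)(F)F | intermediate
19 | (1S,5S,7R)-5-[(2E)-3,7-dimethylocta-2,6-dien-1-yl]-4-methoxy-8,8-dimethyl-7-(3-methylbut-2-en-1-yl)bicyclo[3.3.1]non-3-en-9-one | CC(C)=CCC/C(C)=C/C[C@]12C[C@@H](CC=C(C)C)C(C)(C)[C@H](CC=C1OC)C2=O | intermediate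
20 | (1R,5S,7R)-5-[(2E)-3,7-dimethylocta-2,6-dien-1-yl]-4-methoxy-8,8-dimethyl-7-(3-methylbut-2-en-1-yl)bicyclo[3.3.1]non-3-ene-2,9-dione | CC(C)=CCC/C(C)=C/C[C@]12C[C@@H](CC=C(C)C)C(C)(C)[C@H](C(=O)C=C1OC)C2=O | intermediate
21 | 3,4-dihydroxybenzoic acid | OC(=O)c1ccc(O)c(O)c1 | starting material
22 | tert-butyldimethylsilyl 3,4-bis(tert-butyldimethylsilyloxy)benzoate | CC(C)(C)[Si](C)(C)OC(=O)c1ccc(O[Si](C)(C)C(C)(C)C)c(O[Si](C)(C)C(C)(C)C)c1 | intermediate
23 | 3,4-bis(tert-butyldimethylsilyloxy)benzoyl chloride | ClC(=O)c1ccc(O[Si](C)(C)C(C)(C)C)c(O[Si](C)(C)C(C)(C)C)c1 | intermediate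
24 | C3-lithio derivative of 20 (vinyllithium between C2=O and C4–OMe) | CC(C)=CCC/C(C)=C/C[C@]12C[C@@H](CC=C(C)C)C(C)(C)[C@H](C(=O)C([Li])=C1OC)C2=O | intermediate
25 | (1S,5S,7R)-3-[3,4-bis(tert-butyldimethylsilyloxy)benzoyl]-5-[(2E)-3,7-dimethylocta-2,6-dien-1-yl]-4-methoxy-8,8-dimethyl-7-(3-methylbut-2-en-1-yl)bicyclo[3.3.1]non-3-ene-2,9-dione | CC(C)=CCC/C(C)=C/C[C@]12C[C@@H](CC=C(C)C)C(C)(C)[C@H](C(=O)C(C(=O)c3ccc(O[Si](C)(C)C(C)(C)C)c(O[Si](C)(C)C(C)(C)C)c3)=C1OC)C2=O | intermediate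
26 | C1 (bridgehead) lithio derivative of 25 | CC(C)=CCC/C(C)=C/C[C@]12C[C@@H](CC=C(C)C)C(C)(C)[C@]([Li])(C(=O)C(C(=O)c3ccc(O[Si](C)(C)C(C)(C)C)c(O[Si](C)(C)C(C)(C)C)c3)=C1OC)C2=O | intermediate
27 | (1S,5S,7R)-3-[3,4-bis(tert-butyldimethylsilyloxy)benzoyl]-5-[(2E)-3,7-dimethylocta-2,6-dien-1-yl]-4-methoxy-8,8-dimethyl-1,7-bis(3-methylbut-2-en-1-yl)bicyclo[3.3.1]non-3-ene-2,9-dione | CC(C)=CCC/C(C)=C/C[C@]12C[C@@H](CC=C(C)C)C(C)(C)[C@](CC=C(C)C)(C(=O)C(C(=O)c3ccc(O[Si](C)(C)C(C)(C)C)c(O[Si](C)(C)C(C)(C)C)c3)=C1OC)C2=O | intermediate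
28 | (1S,5S,7R)-3-(3,4-dihydroxybenzoyl)-5-[(2E)-3,7-dimethylocta-2,6-dien-1-yl]-4-hydroxy-8,8-dimethyl-1,7-bis(3-methylbut-2-en-1-yl)bicyclo[3.3.1]non-3-ene-2,9-dione (CNP0160101.3) | CC(C)=CCC/C(C)=C/C[C@]12C[C@@H](CC=C(C)C)C(C)(C)[C@](CC=C(C)C)(C(=O)C(C(=O)c3ccc(O)c(O)c3)=C1O)C2=O | target

**Step count**
Total: 14 steps. Longest linear sequence: 11 steps (1, 2, 3, 4, 6, 7, 8, 9, 12, 13, 14); steps 5, 10 and 11 make the two side inputs.

**Three steps most likely to fail, each with a fallback**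

Step 8 (fluoride-abstraction ring closure). The cation may eliminate or undergo a 1,2-hydride shift from C7, or the bis(enol ether) may not tolerate BF3. The fallback sets out from 17 and comes back at 20, so it replaces steps 8 and 9. The doubly allylic ring CH2 of 17 is oxidised first (t-BuOOH, PhI(OAc)2, K2CO3, EtOAc, −20 °C, easier than the later mono-allylic oxidation) to the cross-conjugated dienone 4-geranyl-4-[(2R)-2-(2-fluoropropan-2-yl)-5-methylhex-4-en-1-yl]-3,5-dimethoxycyclohexa-2,5-dien-1-one F1, whose vinylogous esters tolerate protic media. Solvolysis in (CF3)2CHOH buffered with K2HPO4 (0 °C → rt) ionises the C–F bond by hydrogen bonding, with no Lewis acid to bind the dienone carbonyl. The α-carbon of one of the two diastereotopic vinylogous esters then closes ring B under the same C7 control, and loss of the methyl group from the oxocarbenium ion gives 20 directly.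

Step 13 (prenylation of the bridgehead next to the gem-dimethyl carbon). The hindered bridgehead anion may not be alkylated. The fallback sets out from 25 and comes back at 27. The anion is trapped with the small electrophile I2 (LiTMP, THF, −78 °C; then I2) to give the bridgehead iodide (1R,5S,7R)-3-[3,4-bis(tert-butyldimethylsilyloxy)benzoyl]-5-geranyl-1-iodo-4-methoxy-8,8-dimethyl-7-prenylbicyclo[3.3.1]non-3-ene-2,9-dione F2. The C–C bond is then made through the bridgehead radical instead of the anion (Keck allylation: allylSnBu3, azobisisobutyronitrile, benzene, 80 °C) to give the (1S,5S,7R) 1-allyl analogue of 27 F3. Cross-metathesis in 2-methyl-2-butene with the second-generation Grubbs catalyst RuCl2(=CHPh)(PCy3)(H2IMes) at rt converts allyl into prenyl and gives 27; the terminal alkene reacts much faster than the trisubstituted geranyl and prenyl alkenes, so the reaction is stopped at full conversion of F3.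

Step 9 (allylic oxidation at C2). The oxidant may not discriminate between C2 and the many other allylic positions. The fallback sets out from 19 and comes back at 20. The enol ether is hydrolysed (1 M HCl, THF, 0 °C) to (1S,5S,7R)-5-geranyl-8,8-dimethyl-7-prenylbicyclo[3.3.1]nonane-4,9-dione F4. Dehydrogenation with 2-iodoxybenzoic acid (DMSO, 65 °C; only C3 of the C4 ketone can enolise) gives (1S,5S,7R)-5-geranyl-8,8-dimethyl-7-prenylbicyclo[3.3.1]non-2-ene-4,9-dione F5. Wacker-type oxidation of the enone β-carbon C2 (Na2PdCl4 cat., t-BuOOH, AcOH–H2O, 50 °C; the trisubstituted alkenes are inert) gives (1R,5S,7R)-5-geranyl-8,8-dimethyl-7-prenylbicyclo[3.3.1]nonane-2,4,9-trione F6. O-Methylation (Me2SO4, K2CO3, acetone) gives 20 together with (1R,5S,7R)-5-geranyl-2-methoxy-8,8-dimethyl-7-prenylbicyclo[3.3.1]non-2-ene-4,9-dione F7, which is separated and recycled to F6 by hydrolysis.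

**Further compounds**
F1 | step 8 | 4-[(2E)-3,7-dimethylocta-2,6-dien-1-yl]-4-[(2R)-2-(2-fluoropropan-2-yl)-5-methylhex-4-en-1-yl]-3,5-dimethoxycyclohexa-2,5-dien-1-one | CC(C)=CCC/C(C)=C/CC1(C[C@@H](CC=C(C)C)C(C)(C)F)C(OC)=CC(=O)C=C1OC
F2 | step 13 | (1R,5S,7R)-3-[3,4-bis(tert-butyldimethylsilyloxy)benzoyl]-5-[(2E)-3,7-dimethylocta-2,6-dien-1-yl]-1-iodo-4-methoxy-8,8-dimethyl-7-(3-methylbut-2-en-1-yl)bicyclo[3.3.1]non-3-ene-2,9-dione | CC(C)=CCC/C(C)=C/C[C@]12C[C@@H](CC=C(C)C)C(C)(C)[C@](I)(C(=O)C(C(=O)c3ccc(O[Si](C)(C)C(C)(C)C)c(O[Si](C)(C)C(C)(C)C)c3)=C1OC)C2=O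
F3 | step 13 | (1S,5S,7R)-3-[3,4-bis(tert-butyldimethylsilyloxy)benzoyl]-5-[(2E)-3,7-dimethylocta-2,6-dien-1-yl]-4-methoxy-8,8-dimethyl-7-(3-methylbut-2-en-1-yl)-1-(prop-2-en-1-yl)bicyclo[3.3.1]non-3-ene-2,9-dione | CC(C)=CCC/C(C)=C/C[C@]12C[C@@H](CC=C(C)C)C(C)(C)[C@](CC=C)(C(=O)C(C(=O)c3ccc(O[Si](C)(C)C(C)(C)C)c(O[Si](C)(C)C(C)(C)C)c3)=C1OC)C2=O
F4 | step 9 | (1S,5S,7R)-5-[(2E)-3,7-dimethylocta-2,6-dien-1-yl]-8,8-dimethyl-7-(3-methylbut-2-en-1-yl)bicyclo[3.3.1]nonane-4,9-dione | CC(C)=CCC/C(C)=C/C[C@]12C[C@@H](CC=C(C)C)C(C)(C)[C@H](CCC1=O)C2=O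
F5 | step 9 | (1S,5S,7R)-5-[(2E)-3,7-dimethylocta-2,6-dien-1-yl]-8,8-dimethyl-7-(3-methylbut-2-en-1-yl)bicyclo[3.3.1]non-2-ene-4,9-dione | CC(C)=CCC/C(C)=C/C[C@]12C[C@@H](CC=C(C)C)C(C)(C)[C@H](C=CC1=O)C2=O
F6 | step 9 | (1R,5S,7R)-5-[(2E)-3,7-dimethylocta-2,6-dien-1-yl]-8,8-dimethyl-7-(3-methylbut-2-en-1-yl)bicyclo[3.3.1]nonane-2,4,9-trione | CC(C)=CCC/C(C)=C/C[C@]12C[C@@H](CC=C(C)C)C(C)(C)[C@H](C(=O)CC1=O)C2=O
F7 | step 9 | (1R,5S,7R)-5-[(2E)-3,7-dimethylocta-2,6-dien-1-yl]-2-methoxy-8,8-dimethyl-7-(3-methylbut-2-en-1-yl)bicyclo[3.3.1]non-2-ene-4,9-dione | CC(C)=CCC/C(C)=C/C[C@]12C[C@@H](CC=C(C)C)C(C)(C)[C@H](C(OC)=CC1=O)C2=O
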